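## Retrosynthetic overview

- Last bond: the diene C–C bond between the chain and the vinyl butenolide, by Stille coupling of a trisubstituted (E)-alkenyl iodide with an (E)-2-stannylvinyl butenolide (from 4-bromofuran-2(5H)-one and (E)-1,2-bis(tributylstannyl)ethene).
- (E)-Alkylidene lactone C=C: aldol addition then E1cB dehydration between the chiral γ-lactone enolate and a C11 iodo-dienal.
- Key bond: the CH2–CH2 bond next to the central trisubstituted alkene, formed together with that (E)-alkene by a Johnson–Claisen [3,3]-sigmatropic rearrangement of an isopropenyl carbinol (from pent-4-yn-1-ol by carboalumination/iodination, oxidation and isopropenylmagnesium bromide addition).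
- Stereocentre: bought in (S)-5-(hydroxymethyl)dihydrofuran-2(3H)-one (L-glutamic acid series); oxidation and isopropylidene Wittig give the (S)-alkenyl lactone.
- Rings: neither ring is built; the γ-lactone (chiral pool) is joined to the chain first (aldol), the butenolide (bought as 4-bromofuran-2(5H)-one) last (Stille).

Assumption: the four bought building blocks are catalogue compounds; metal alkoxide forms of a product before quench, oxaphosphetanes and catalytic-cycle species are not counted as separate compounds.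

## Route

Step 1
Reactants: 1 (S)-5-(hydroxymethyl)dihydrofuran-2(3H)-one
Product: 2 (S)-5-oxotetrahydrofuran-2-carbaldehyde
Conditions: IBX (2-iodoxybenzoic acid, 2 equiv), EtOAc, 75 °C, 3 h; cool, filter, concentrate; crude used at once
Reagents that add atoms: none
Why: IBX oxidation of the primary alcohol stops at the aldehyde under neutral, non-aqueous conditions, so the α-oxygenated (S) centre bought in 1 is not epimerised and the water-soluble aldehyde is isolated by filtration alone.

Step 2
Reactants: 2 (S)-5-oxotetrahydrofuran-2-carbaldehyde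
Product: 3 (S)-5-(2-methylprop-1-en-1-yl)dihydrofuran-2(3H)-one
Conditions: i-PrPPh3I (1.3 equiv), n-BuLi (1.25 equiv), THF, 0 °C, 30 min; then 2, −78 °C → 0 °C
Reagents that add atoms: isopropyltriphenylphosphonium iodide, CC(C)[P+](c1ccccc1)(c1ccccc1)c1ccccc1.[I-]
Why: Wittig olefination with the non-stabilised isopropylidene ylide at −78 °C outpaces enolisation of the aldehyde and attack on the lactone carbonyl, so the (S) centre is carried over unchanged, and no alkene geometry arises because the new terminus is CMe2.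

Step 3
Reactants: 4 pent-4-yn-1-ol
Product: 6 (E)-5-iodo-4-methylpent-4-en-1-ol, via alkenylalane 5 (not isolated)
Conditions: AlMe3 (3 equiv), Cp2ZrCl2 (0.25 equiv), CH2Cl2, 0 °C → rt, 16 h; then I2 (1.3 equiv), THF, −30 → 0 °C; aqueous work-up
Reagents that add atoms: trimethylaluminium, C[Al](C)C; iodine, II
Why: Negishi zirconium-catalysed carboalumination adds Me–Al syn across the terminal alkyne with Al at the terminus, and iodinolysis with retention gives the (E)-trisubstituted alkenyl iodide as a single regio- and stereoisomer.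

Step 4
Reactants: 6 (E)-5-iodo-4-methylpent-4-en-1-ol
Product: 7 (E)-5-iodo-4-methylpent-4-enal
Conditions: Dess–Martin periodinane (1.2 equiv), CH2Cl2, 0 °C → rt, 1 h
Reagents that add atoms: none
Why: Dess–Martin oxidation of the primary alcohol to the aldehyde is neutral and leaves the alkenyl iodide untouched.

Step 5
Reactants: 7 (E)-5-iodo-4-methylpent-4-enal
Product: 8 (6E)-7-iodo-2,6-dimethylhepta-1,6-dien-3-ol (racemic)
Conditions: CH2=C(CH3)MgBr (1.3 equiv), THF, −78 → −40 °C; then aq. NH4Cl
Reagents that add atoms: isopropenylmagnesium bromide, C=C(C)[Mg]Br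
Why: Grignard 1,2-addition to the aldehyde at −78 °C (no iodine–magnesium exchange on the alkenyl iodide at this temperature) gives the 2-substituted allylic alcohol needed for the Claisen step, and the new carbinol centre is left racemic on purpose because it becomes sp2 in step 6.

Step 6
Reactants: 8 (6E)-7-iodo-2,6-dimethylhepta-1,6-dien-3-ol
Product: 11 ethyl (4E,8E)-9-iodo-4,8-dimethylnona-4,8-dienoate, via mixed orthoester 9 (not isolated), via ketene acetal 10 (not isolated)
Conditions: MeC(OEt)3 (6 equiv), EtCO2H (0.1 equiv), 140 °C, 3 h, EtOH distilled off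
Reagents that add atoms: triethyl orthoacetate, CC(OCC)(OCC)OCC
Why: Johnson–Claisen orthoester rearrangement (acid-catalysed exchange to 9, loss of EtOH to 10, then a chair-like [3,3]-sigmatropic shift with the iodoalkenyl-ethyl chain equatorial) forms the C2–C3 bond and the (4E)-trisubstituted alkene, typically >95:5 E, while erasing the racemic carbinol centre.

Step 7
Reactants: 11 ethyl (4E,8E)-9-iodo-4,8-dimethylnona-4,8-dienoate
Product: 12 (4E,8E)-9-iodo-4,8-dimethylnona-4,8-dienal
Conditions: i-Bu2AlH (1.1 equiv), CH2Cl2, −78 °C, 1 h; then H2O, −78 °C → rt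
Reagents that add atoms: none
Why: Partial ester reduction with i-Bu2AlH at −78 °C stops at a tetrahedral aluminium hemiacetal that survives until hydrolysis, so only the aldehyde forms, and the alkenyl iodide and alkenes are inert.

Step 8
Reactants: 3 (S)-5-(2-methylprop-1-en-1-yl)dihydrofuran-2(3H)-one; 12 (4E,8E)-9-iodo-4,8-dimethylnona-4,8-dienal
Product: 14 (5S)-3-[(4E,8E)-1-hydroxy-9-iodo-4,8-dimethylnona-4,8-dien-1-yl]-5-(2-methylprop-1-en-1-yl)dihydrofuran-2(3H)-one (diastereomer mixture), via lithium enolate 13 (not isolated)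
Conditions: LiN(i-Pr)2 (1.1 equiv), THF, −78 °C, 45 min; then 12, −78 °C, 30 min; AcOH (1.2 equiv), −78 °C
Reagents that add atoms: none
Why: Directed aldol addition of the kinetic lithium enolate of the lactone to the aldehyde outpaces proton transfer at −78 °C; the C5 centre is not acidic and is untouched, and the two new centres need no control because both are removed in step 9.

Step 9
Reactants: 14 (5S)-3-[(4E,8E)-1-hydroxy-9-iodo-4,8-dimethylnona-4,8-dien-1-yl]-5-(2-methylprop-1-en-1-yl)dihydrofuran-2(3H)-one
Product: 16 (3E,5S)-3-[(4E,8E)-9-iodo-4,8-dimethylnona-4,8-dien-1-ylidene]-5-(2-methylprop-1-en-1-yl)dihydrofuran-2(3H)-one, via mesylate 15 (not isolated)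
Conditions: MsCl (1.5 equiv), Et3N (3 equiv), CH2Cl2, 0 °C, 30 min; then DBU (3 equiv), 0 °C → rt, 2 h
Reagents that add atoms: none
Why: Mesylation then DBU-promoted E1cB elimination through the lactone enolate gives the thermodynamically preferred (E)-alkylidene lactone (chain anti to C=O) from every aldol diastereomer, and C5 is unaffected.

Step 10
Reactants: 17 4-bromofuran-2(5H)-one; 18 (E)-1,2-bis(tributylstannyl)ethene (2 equiv)
Product: 19 (E)-4-[2-(tributylstannyl)ethenyl]furan-2(5H)-one
Conditions: Pd(PPh3)4 (5 mol%), toluene, 80 °C, dark; chromatography on Et3N-deactivated silica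
Reagents that add atoms: none
Why: Migita–Kosugi–Stille coupling of the activated β-bromo enoate with a twofold excess of the distannane transfers one stannylvinyl group with retention of the (E) geometry, the excess suppressing double coupling.

Step 11
Reactants: 16 (3E,5S)-3-[(4E,8E)-9-iodo-4,8-dimethylnona-4,8-dien-1-ylidene]-5-(2-methylprop-1-en-1-yl)dihydrofuran-2(3H)-one; 19 (E)-4-[2-(tributylstannyl)ethenyl]furan-2(5H)-one
Product: 20 (3E,5S)-3-[(4E,8E,10E)-4,8-dimethyl-11-(5-oxo-2,5-dihydrofuran-3-yl)undeca-4,8,10-trien-1-ylidene]-5-(2-methylprop-1-en-1-yl)dihydrofuran-2(3H)-one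
Conditions: Pd2(dba)3 (5 mol%), AsPh3 (40 mol%), CuI (10 mol%), degassed DMF, rt, dark
Reagents that add atoms: none
Why: Stille coupling joins the two sp2 carbons with retention at both partners to give the (8E,10E)-diene, and the neutral room-temperature conditions with the weakly donating AsPh3 ligand leave both lactones, the Michael acceptors and the allylic lactone C–O bond (no ionisation by zerovalent palladium) intact, so the (S) centre and all four alkene geometries are those of the target.

## Compound list

1 | (S)-5-(hydroxymethyl)dihydrofuran-2(3H)-one | OC[C@@H]1CCC(=O)O1 | starting material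
2 | (S)-5-oxotetrahydrofuran-2-carbaldehyde | O=C[C@@H]1CCC(=O)O1 | intermediate
3 | (S)-5-(2-methylprop-1-en-1-yl)dihydrofuran-2(3H)-one | CC(C)=C[C@@H]1CCC(=O)O1 | intermediate
4 | pent-4-yn-1-ol | C#CCCCO | starting material
5 | dimethyl{(1E)-5-[(dimethylalumanyl)oxy]-2-methylpent-1-en-1-yl}alumane (alkenylalane, not isolated) | C/C(CCCO[Al](C)C)=C\[Al](C)C | intermediate
6 | (E)-5-iodo-4-methylpent-4-en-1-ol | OCCC/C(C)=C/I | intermediate
7 | (E)-5-iodo-4-methylpent-4-enal | O=CCC/C(C)=C/I | intermediate
8 | (6E)-7-iodo-2,6-dimethylhepta-1,6-dien-3-ol (racemic at C3) | C=C(C)C(O)CC/C(C)=C/I | intermediate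
9 | (6E)-3-(1,1-diethoxyethoxy)-7-iodo-2,6-dimethylhepta-1,6-diene (mixed orthoester, not isolated) | CCOC(C)(OCC)OC(CC/C(C)=C/I)C(C)=C | intermediate
10 | (6E)-3-[(1-ethoxyethenyl)oxy]-7-iodo-2,6-dimethylhepta-1,6-diene (ketene acetal, not isolated) | C=C(OCC)OC(CC/C(C)=C/I)C(C)=C | intermediate
11 | ethyl (4E,8E)-9-iodo-4,8-dimethylnona-4,8-dienoate | CCOC(=O)CC/C(C)=C/CC/C(C)=C/I | intermediate
12 | (4E,8E)-9-iodo-4,8-dimethylnona-4,8-dienal | O=CCC/C(C)=C/CC/C(C)=C/I | intermediate
13 | lithium (5S)-5-(2-methylprop-1-en-1-yl)-4,5-dihydrofuran-2-olate (lithium enolate, not isolated) | CC(C)=C[C@@H]1CC=C(O[Li])O1 | intermediate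
14 | (5S)-3-[(4E,8E)-1-hydroxy-9-iodo-4,8-dimethylnona-4,8-dien-1-yl]-5-(2-methylprop-1-en-1-yl)dihydrofuran-2(3H)-one (mixture at C3 and the carbinol carbon) | CC(C)=C[C@@H]1CC(C(O)CC/C(C)=C/CC/C(C)=C/I)C(=O)O1 | intermediate
15 | (4E,8E)-9-iodo-4,8-dimethyl-1-[(5S)-5-(2-methylprop-1-en-1-yl)-2-oxotetrahydrofuran-3-yl]nona-4,8-dien-1-yl methanesulfonate (mesylate, not isolated) | CC(C)=C[C@@H]1CC(C(OS(C)(=O)=O)CC/C(C)=C/CC/C(C)=C/I)C(=O)O1 | intermediate
16 | (3E,5S)-3-[(4E,8E)-9-iodo-4,8-dimethylnona-4,8-dien-1-ylidene]-5-(2-methylprop-1-en-1-yl)dihydrofuran-2(3H)-one | CC(C)=C[C@@H]1C/C(=C\CC/C(C)=C/CC/C(C)=C/I)C(=O)O1 | intermediate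
17 | 4-bromofuran-2(5H)-one | BrC1=CC(=O)OC1 | starting material
18 | (E)-1,2-bis(tributylstannyl)ethene | CCCC[Sn](CCCC)(CCCC)/C=C/[Sn](CCCC)(CCCC)CCCC | starting material
19 | (E)-4-[2-(tributylstannyl)ethenyl]furan-2(5H)-one | CCCC[Sn](CCCC)(CCCC)/C=C/C1=CC(=O)OC1 | intermediate
20 | (3E,5S)-3-[(4E,8E,10E)-4,8-dimethyl-11-(5-oxo-2,5-dihydrofuran-3-yl)undeca-4,8,10-trien-1-ylidene]-5-(2-methylprop-1-en-1-yl)dihydrofuran-2(3H)-one | CC(C)=C[C@@H]1C/C(=C\CC/C(C)=C/CC/C(C)=C/C=C/C2=CC(=O)OC2)C(=O)O1 | target

## Step count and risks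

Total steps: 11. Longest linear sequence: 8 (steps 3, 4, 5, 6, 7, 8, 9 and 11, from pent-4-yn-1-ol).

Three steps most likely to fail:

Step 2. The α-oxygenated aldehyde 2 can enolise (loss of ee) or give low yields with the hindered, strongly basic isopropylidene ylide. The fallback sets out from 2 and builds the trisubstituted alkene by metathesis instead. Compound 2 is methylenated with the smaller ylide Ph3P=CH2 (MePPh3Br, KN(SiMe3)2, THF, −78 °C) to give (S)-5-ethenyldihydrofuran-2(3H)-one F1. Cross-metathesis of F1 with neat 2-methylbut-2-ene and the achiral second-generation Grubbs catalyst (CH2Cl2, 40 °C) then installs the 2-methylprop-1-enyl group. The fallback comes back to the route at 3.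

Step 9. The elimination may give too much of the (Z)-alkylidene lactone, or base may move the exocyclic alkene into the ring. The fallback sets out from 3 and replaces the aldol/dehydration pair by a phosphonate olefination. Compound 3 is treated with LiN(i-Pr)2 (2.2 equiv) and ClP(O)(OEt)2 in THF (−78 °C → rt; enol phosphate to phosphonate 1,3-shift) to give diethyl [(5S)-5-(2-methylprop-1-en-1-yl)-2-oxotetrahydrofuran-3-yl]phosphonate F2. Horner–Wadsworth–Emmons reaction of F2 with aldehyde 12 (NaH, THF, 0 °C) gives the alkylidene lactone without passing through 14. The fallback comes back to the route at 16.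

Step 10. The mono-coupling may over-react to the bis-butenolide, or the electron-poor stannane 19 may protodestannylate on purification. The fallback sets out from 16 and 18 and puts the tin on the chain instead of on the butenolide. Compound 16 is coupled with excess 18 (PdCl2(MeCN)2, DMF, rt) to give (3E,5S)-3-[(4E,8E,10E)-4,8-dimethyl-11-(tributylstannyl)undeca-4,8,10-trien-1-ylidene]-5-(2-methylprop-1-en-1-yl)dihydrofuran-2(3H)-one F3. F3 is then Stille-coupled with 17 (Pd2(dba)3, AsPh3, CuI, DMF, rt). The fallback comes back to the route at 20, so 19 is never made.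

Further compounds
F1 | step 2 | (S)-5-ethenyldihydrofuran-2(3H)-one | C=C[C@@H]1CCC(=O)O1
F2 | step 9 | diethyl [(5S)-5-(2-methylprop-1-en-1-yl)-2-oxotetrahydrofuran-3-yl]phosphonate | CC(C)=C[C@@H]1CC(P(=O)(OCC)OCC)C(=O)O1
F3 | step 10 | (3E,5S)-3-[(4E,8E,10E)-4,8-dimethyl-11-(tributylstannyl)undeca-4,8,10-trien-1-ylidene]-5-(2-methylprop-1-en-1-yl)dihydrofuran-2(3H)-one | CC(C)=C[C@@H]1C/C(=C\CC/C(C)=C/CC/C(C)=C/C=C/[Sn](CCCC)(CCCC)CCCC)C(=O)O1
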